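By 17 min the autumn run has turned 44.5 % of its starting material into product and the dusk run 21.7 %, twice the share, and the catalyst charge is the same in both, so you want the rule that sets this share.

| flask | starting material | reagent | catalyst | time |
|---|---|---|---|---|
| midnight | 0.400 M | 0.600 M | 0.0120 M |  |
| dusk | 0.240 M | 0.440 M | 0.0120 M |  |
| spring | 1.20 M | 0.600 M | 0.0120 M |  |
| autumn | 0.400 M | 1.20 M | 0.0120 M |  |
| dawn | 0.800 M | 0.200 M | 0.0120 M | 17 min |

- midnight run (time / min: [product] / M): 0.68: 0.015; 1.1: 0.022; 1.7: 0.036; 2.7: 0.053; 4.3: 0.070; 6.8: 0.082; 11: 0.104; 17: 0.111
- dusk run (time / min: [product] / M): 0.68: 0.005; 1.1: 0.011; 1.7: 0.018; 2.7: 0.023; 4.3: 0.032; 6.8: 0.042; 11: 0.049; 17: 0.052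
- spring run (time / min: [product] / M): 0.68: 0.037; 1.1: 0.060; 1.7: 0.084; 2.7: 0.124; 4.3: 0.170; 6.8: 0.208; 11: 0.252; 17: 0.270
- autumn run (time / min: [product] / M): 0.68: 0.032; 1.1: 0.046; 1.7: 0.068; 2.7: 0.098; 4.3: 0.129; 6.8: 0.149; 11: 0.175; 17: 0.178

(scatter of a reading: 0.003 M)

- Overall: starting material + reagent -> product, with catalyst as catalyst.
- Constant volume, constant temperature.
- A reading of a species includes what of it is bound.
- An order is taken over about fifteen percent of the charge, up and down.

1. how the opening rate goes with [starting material] round the charge of the midnight run: the exponent of the rate at two percent of starting material gone to product (one fixed amount of product, the same in the runs compared)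
2. how the opening rate goes with [reagent] round the charge of the midnight run: the exponent of the rate at two percent of starting material gone to product
3. product in the dawn run at 17 min, as a share of the starting material charged

My reckoning supposes that starting material leaves by two routes, one taking reagent and one not. The odds of product at a given time are then the mean [reagent] divided by a constant concentration. I take the mean as the charge less half the product, and I multiply it by (1 − share)/share, which gives the last entry of each line:

- midnight: share 27.7 %, mean [reagent] 0.544 M, split 1.42 M
- dusk: share 21.7 %, mean [reagent] 0.414 M, split 1.50 M
- spring: share 22.5 %, mean [reagent] 0.465 M, split 1.60 M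
- autumn: share 44.5 %, mean [reagent] 1.11 M, split 1.39 M

Read down the lines. Going from midnight to autumn, the mean [reagent] rises from 0.544 M to 1.11 M and the share rises with it, yet the split goes from 1.42 M to 1.39 M. The spring run makes more product than the midnight run, but its share is smaller, at 22.5 %, and its mean [reagent] is lower too, with a split of 1.60 M. The mean of the splits, 1.48 M, I call the split reagent, the [reagent] at which the two routes would share the starting material evenly by that time.

In the dawn run reagent is the limiting reagent, 0.200 M against 0.800 M of starting material. Every line is read at 17 min, the time asked of dawn, so no time correction is needed, but the depletion of reagent has to be reckoned. The charge as it stands gives 11.9 %; subtracting half of that product from the reagent gives 9.35 %, a second pass gives 9.93 %, and a third gives 9.80 %, the figure I commit to, at which the product of the dawn run has taken 39.2 % of the reagent charged.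

The forecast says 9.3 %, with orders 0.9 in starting material and 1.02 in reagent. It starts from “The runs level off well short of full conversion” and reads that as an approach to equilibrium, and its dawn figure is lower than mine.

The dawn run gives 9.45 %, with orders 0.97 and 1.1.

    catalyst + starting material ⇌ catalyst-substrate complex, settled at all times (1.040 L mol⁻¹)
    catalyst-substrate complex + reagent → product + catalyst (23.94 L mol⁻¹ min⁻¹)
    2 catalyst ⇌ resting dimer, settled at all times (168.0 L mol⁻¹)
    starting material → decomposed substrate (0.1494 min⁻¹)

Starting material goes to decomposed substrate at 0.149 min⁻¹, a step that takes no reagent. Read backwards, the dawn share gives a split of 1.55 M, against the 1.48 M carried from the earlier runs. Set into the midnight run, the dawn split gives a share of 26.0 % at 17 min, above a quarter, and the midnight run reaches a quarter of its charge at 9.78 min.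

The data are calculated for an exercise; the scatter is artificial.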